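All runs are calculated with made-up constants; scatter was added.

Turns per hour is the unit for these flasks. Spent carrier takes up salt from the second phase and becomes fresh carrier; fresh carrier turns starting material into target and is spent again, while added ligand and target can hold it idle.

| flask | starting material | salt in the second phase | spent carrier | added ligand | remark | time | volume of the second phase over the first |
|---|---|---|---|---|---|---|---|
| teal | 0.20 M (fed, over 2.5 h) | 2.5 equiv | 9.3 mol% | 10 mM | run made earlier |  |  |
| violet | 0.20 M (fed, over 2.5 h) | 2.5 equiv | 9.3 mol% | 11 mM | run made earlier |  |  |
| blue | 0.29 M (fed, over 2.5 h) | 2.5 equiv | 9.3 mol% | 14 mM | run made earlier |  |  |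
| winter | 0.20 M (fed, over 0.80 h) | 5.00 equiv | 9.3 mol% | 14 mM |  | 20 h | 1.0 |
| summer | 0.20 M (fed, over 2.5 h) | 1.70 equiv | 9.3 mol% | 14 mM |  | 20 h | 1.0 |
| noon | 0.20 M (fed, over 2.5 h) | 7.50 equiv | 9.3 mol% | 8.0 mM |  | 20 h | 1.0 |
| dawn | 0.30 M (fed, over 2.5 h) | 3.80 equiv | 2.5 mol% | 14 mM |  | 20 h | 1.0 |
| spring | 0.20 M (fed, over 2.5 h) | 2.50 equiv | 9.3 mol% | 14 mM |  | 20 h | 1.0 |

- teal (time / h: target / %, starting material / %): 1.50: 2, 59; 3.00: 7, 96; 6.00: 3, 99; 10.0: 11, 92; 20.0: 23, 85
- violet (time / h: target / %, starting material / %): 1.50: 0, 62; 3.00: 1, 99; 6.00: 3, 95; 10.0: 10, 93; 20.0: 21, 84
- blue (time / h: target / %, starting material / %): 2.00: 3, 81; 5.00: 8, 96; 10.0: 14, 83; 15.0: 20, 85; 20.0: 23, 74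

(readings scatter by 2 percentage points)

- target is meant together with its idle complex B
- in the second phase: salt in the second phase, spent salt in the second phase; everything else is in the first
- charges count per volume of the first phase; a concentration in a rate is the amount of a species over the volume of its own phase; every rate counts per litre of the first phase
- candidate steps: spent carrier + salt in the second phase <-> fresh carrier + spent salt in the second phase; starting material + fresh carrier -> target + spent carrier; added ligand + fresh carrier <-> idle complex A; target + fresh carrier <-> idle complex B
- the earlier runs hold the two phases in the same ratio of volumes as the flask asked about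
- percentages count the whole charge, also what has not yet gone in

- the flasks by amount of target, in percent of the starting material charged, highest first, at 20 h (winter / summer / noon / dawn / spring)
- the amount of target, in percent of the starting material charged of the flask you put first, at 20 h
- the amount of target, in percent of the starting material charged of the flask you put last, at 20 h

In teal, target goes from 11% at 10.0 h to 23% at 20.0 h, twice the amount in twice the time, and starting material still reads 85%. So target is a small correction on a large pool, and I reckon with a steady rate: P = f·x·t, where P is target in percent of the charge, x the carrier loading, t the time, and f the turning rate, 0.124 h⁻¹, the target made per hour by each carrier charged, the turnover frequency.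

Two chemists read this differently. The titrator says ligand takes carrier one for one, so carrier minus ligand does the work: 8.60 mM in teal and 13.0 mM in blue. Per mM of that, the runs give 0.267 h⁻¹ and 0.257 h⁻¹, a good match. On that rate, noon reaches 28.3%, and dawn, with 7.50 mM of carrier against 14 mM of ligand, makes nothing.

The counter answers that blue's f is 0.124 h⁻¹, the same as teal's, and that teal and violet read 23% and 21%, with a scatter of 2 percentage points. So she counts charged carrier: noon gets 23.0% and dawn 6.18%.

The runs fit both views, and I side with the counter at dawn. My own reckoning puts noon first, between her figure and his, then winter, spring and summer by falling salt, which is a guess, and dawn last near her figure.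

The forecast takes the titrator's side on ligand but gives numbers of its own: noon > winter > spring > summer > dawn, top 55%, low 2%, with dawn “almost dead”.

The flask gives noon > winter > spring > summer > dawn, with noon at 32.3% and dawn at 9.39%.

    spent carrier + salt in the second phase ⇌ fresh carrier + spent salt in the second phase (K = 0.270, k = 0.00630 M⁻¹ min⁻¹)
    starting material + fresh carrier → target + spent carrier (k = 0.0450 M⁻¹ min⁻¹)
    added ligand + fresh carrier ⇌ idle complex A (K = 97.0 M⁻¹, k = 0.240 M⁻¹ min⁻¹)
    target + fresh carrier ⇌ idle complex B, settled at all times (K = 2.30 M⁻¹)

At 20.0 h, dawn still holds 85.1% of its added ligand unbound beside 24.6% of its catalyst as fresh carrier, so the counter takes dawn, whose turning rate, 0.188 h⁻¹, stands above f. At noon, where ligand lies under carrier, the titrator's figure falls nearer the flask.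

Take one more flask, like dawn but with 4.2 mol% of spent carrier, so ligand still exceeds carrier. Dawn's turning rate gives 15.8%, and the computed flask gives 15.4%.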